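The plan rests on cutting C6–C7 (germacrane numbering), the bond shared by the ten-membered carbocycle and the γ-lactone. Because C7 carries C11, the C13–C11–C7 unit is read as an allyl nucleophile and C6 as an aldehyde. One CrCl2-mediated Nozaki–Hiyama–Kishi allylation of an open-chain bis-epoxy aldehyde bearing an allylic chloride closes the carbocycle. It sets C6 and C7 under control of C8 and places an isopropenyl group beside the new C6 hydroxyl. Allylic C–H functionalisations frame this step. Ene chlorination arms a simple prenyl group beforehand. SeO2 afterwards raises C12 to the lactone carbonyl and, last, hydroxylates C5.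

Key step: step 13

Remark on numbering, used for all intermediates:
- C6 is the lactone carbinol carbon and C7 the ring-fusion carbon bearing C11.
- C8 is the angelate carbon and C9 the ring CH2.
- C10 is the methyl-bearing oxirane carbon (methyl = C14); C1, C2 and C3 are the three oxirane CH.
- C4 is the exomethylene carbon (=C15H2) and C5 the free carbinol.
- C12 is the lactone C=O and C13 the lactone =CH2.

Remark on the chemistry: 17–19 are used as C7 epimers, because C7 becomes planar in 20.

Step 1
Reactants: 1 α-methylene-γ-butyrolactone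
Product: 2 2-methylidenebutane-1,4-diol
Conditions: iBu2AlH (2.5 equiv), CH2Cl2, −78 to 0 °C; aq. work-up
Reagents that add atoms: none
Why: Ester-to-alcohol reduction by two 1,2-hydride deliveries, which at low temperature should leave the conjugated exocyclic alkene untouched; no stereocenter is formed.

Step 2
Reactants: 2 2-methylidenebutane-1,4-diol
Product: 3 3-(chloromethyl)but-3-en-1-ol
Conditions: N-chlorosuccinimide, Me2S, CH2Cl2, −20 to 0 °C
Reagents that add atoms: N-chlorosuccinimide O=C1CCC(=O)N1Cl
Why: Corey–Kim halogenation, in which only the alkoxysulfonium salt of the allylic hydroxyl is displaced by chloride while that of the homoallylic hydroxyl reverts to the alcohol on work-up.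

Step 3
Reactants: 3 3-(chloromethyl)but-3-en-1-ol
Product: 4 tert-butyl{[3-(chloromethyl)but-3-en-1-yl]oxy}dimethylsilane
Conditions: TBSCl, imidazole, CH2Cl2, 0 °C to rt
Reagents that add atoms: tert-butyldimethylsilyl chloride CC(C)(C)[Si](C)(C)Cl
Why: Standard silylation of the remaining primary alcohol, which the allylic chloride tolerates.

Step 4
Reactants: 5 3-methylbut-2-enal (prenal); 6 allenylboronic acid pinacol ester
Product: 7 (4S)-6-methylhept-5-en-1-yn-4-ol
Conditions: (S)-TRIP phosphoric acid (5 mol %), 4 Å MS, toluene, −20 °C; aq. work-up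
Reagents that add atoms: none
Why: Chiral phosphoric acid-catalysed propargylation through a closed six-membered transition state with allenyl-to-propargyl transposition, in which the (S)-acid should shield one aldehyde face and set C8 as S, the mirror image of the known (R)-acid to (R)-carbinol sense for aryl and alkenyl aldehydes.

Step 5
Reactants: 7 (4S)-6-methylhept-5-en-1-yn-4-ol
Product: 8 (4S)-4-(tert-butyldimethylsilyloxy)-6-methylhept-5-en-1-yne
Conditions: TBSCl, imidazole, DMF, rt
Reagents that add atoms: tert-butyldimethylsilyl chloride CC(C)(C)[Si](C)(C)Cl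
Why: Standard silylation that turns O8 into a poor leaving group for the later organochromium step; C8 is untouched.

Step 6
Reactants: 8 (4S)-4-(tert-butyldimethylsilyloxy)-6-methylhept-5-en-1-yne
Product: 11 (2E,5S)-5-(tert-butyldimethylsilyloxy)-3,7-dimethylocta-2,6-dien-1-ol, via alkenylalane 9 (not isolated), via lithium alanate 10 (not isolated)
Conditions: Me3Al, Cp2ZrCl2 (20 mol %), CH2Cl2, 0 °C to rt; n-BuLi, THF, −78 °C; (CH2O)n, rt; aq. work-up
Reagents that add atoms: trimethylaluminium C[Al](C)C; formaldehyde (as paraformaldehyde) C=O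
Why: Negishi zirconium-catalysed carboalumination adds CH3 (C14) and aluminium syn across the terminal alkyne, which fixes the E geometry of C1=C10, and the alanate is hydroxymethylated (C2) with retention while the prenyl alkene stays inert.

Step 7
Reactants: 11 (2E,5S)-5-(tert-butyldimethylsilyloxy)-3,7-dimethylocta-2,6-dien-1-ol
Product: 12 [(2R,3R)-3-[(2S)-2-(tert-butyldimethylsilyloxy)-4-methylpent-3-en-1-yl]-3-methyloxiran-2-yl]methanol
Conditions: Ti(OiPr)4 (10 mol %), D-(−)-diethyl tartrate (12 mol %), t-BuOOH, 4 Å MS, CH2Cl2, −20 °C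
Reagents that add atoms: tert-butyl hydroperoxide CC(C)(C)OO
Why: Katsuki–Sharpless asymmetric epoxidation, in which only the allylic alcohol binds titanium and the D-tartrate should deliver oxygen to the face that gives the trans (1R,10R)-oxirane, the sense known for geraniol.

Step 8
Reactants: 12 the epoxy alcohol
Product: 13 (2S,3R)-3-[(2S)-2-(tert-butyldimethylsilyloxy)-4-methylpent-3-en-1-yl]-3-methyloxirane-2-carbaldehyde
Conditions: TEMPO (10 mol %), PhI(OAc)2, CH2Cl2, rt
Reagents that add atoms: none
Why: Oxoammonium (TEMPO) oxidation stops at the aldehyde and is mild enough for the oxirane; the stereocenters are unchanged (the descriptor at C1 changes only through ligand priorities).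

Step 9
Reactants: 4 the allylic chloride; 13 the epoxy aldehyde
Product: 16 open-chain (1R,2S,3S,8S,10R)-1,10:2,3-bis-epoxide with C4 exomethylene and 6-OTBS and 8-OTBS and C7=C11 prenyl terminus, via chloroallylborane 14 (not isolated), via syn-chlorohydrin 15 (not isolated)
Conditions: 4 (1.5 equiv), (−)-Ipc2BOMe, LiN(c-C6H11)2 (from HN(c-C6H11)2 and n-BuLi), Et2O, −95 °C; BF3·OEt2; 13, −95 °C; NaOH, H2O2, 0 °C to rt
Reagents that add atoms: none
Why: Brown-type (Z)-γ-chloroallylboration, in which the chlorine cis to CH2B gives the syn chlorohydrin through a chair transition state, the isopinocampheyl groups from (+)-α-pinene choose the aldehyde face (reagent control at C2), and basic peroxide cleaves boron and closes the cis-oxirane by SN2 with inversion at C3.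

Step 10
Reactants: 16 the bis-epoxide
Product: 17 7-chloro-11(13)-ene allylic chloride (C7 epimers)
Conditions: N-chlorosuccinimide (1.1 equiv), PhSeCl (10 mol %), CH2Cl2, 0 °C to rt
Reagents that add atoms: N-chlorosuccinimide O=C1CCC(=O)N1Cl
Why: Selenium-catalysed ene-type allylic chlorination places chlorine on C7 and moves the alkene to C11=C13, and it should prefer the trisubstituted prenyl alkene over C4=C15, which is less substituted and deactivated by the allylic oxirane.

Step 11
Reactants: 17 the allylic chloride
Product: 18 primary alcohol at C6 (8-OTBS kept)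
Conditions: HF·pyridine, pyridine, THF, 0 °C
Reagents that add atoms: none
Why: Sterically differentiated fluoride desilylation, in which the primary silyl ether should cleave well before the hindered secondary one and buffered HF spares the oxiranes and the chloride.

Step 12
Reactants: 18 the primary alcohol
Product: 19 β,γ-unsaturated aldehyde at C6 carrying the C7 allylic chloride
Conditions: Dess–Martin periodinane, pyridine, CH2Cl2, 0 °C
Reagents that add atoms: none
Why: Buffered Dess–Martin oxidation is non-basic and fast, so C4=C15 should not move into conjugation with the new aldehyde.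

Step 13
Reactants: 19 the chloro aldehyde
Product: 21 1β,10α:2α,3α-diepoxy-8α-(tert-butyldimethylsilyloxy)germacra-4(15),11(13)-dien-6α-ol (7αH), via allylchromium dichloride 20 (not isolated)
Conditions: CrCl2 (10 equiv), THF/DMF 4:1, 25 °C, 19 added by syringe pump over 12 h (final 2 mM); H2O work-up
Reagents that add atoms: none
Why: Two equivalents of CrCl2 reduce the allylic chloride in two one-electron steps to the σ-allyl species 20, with trivalent chromium on the primary carbon C13 whichever C7 epimer is used, and 20 adds to the C6 aldehyde through C7 with allyl transposition in a six-membered chair (intramolecular Nozaki–Hiyama–Kishi allylation, a reaction type known for closing ten-membered carbocycles from ω-formyl allylic halides). The carbocycle closes 10-exo-trig at the carbonyl carbon with only C7 of the allyl unit entering the ring, whereas attack through C13 would need a twelve-membered ring outside the cyclic transition state. C7 is controlled by C8: A1,3 strain with the substituent on C11 holds H8 in the alkene plane, so OTBS and the C9 tether lie on opposite faces and the tethered aldehyde can reach only the face anti to OTBS, which gives 7αH. C6 is controlled by the chair, in which C5 and C8 are both equatorial, which gives the anti relationship (6α-OH, later the trans-lactone). Chemoselectivity is needed against the vinyl oxirane and both oxiranes; it rests on the much faster reduction of the allylic chloride and on the absence of iodide, which divalent chromium needs to open vinyl oxiranes. High dilution and the two rigid oxiranes, the cis one acting as a turn, should favour ring closure over oligomerisation.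

Step 14
Reactants: 21 the carbocyclic alcohol
Product: 22 6α,12-diol (C12H3 oxidised to C12H2OH)
Conditions: SeO2 (0.3 equiv), t-BuOOH (2 equiv), CH2Cl2, 0 °C, stopped at monohydroxylation
Reagents that add atoms: tert-butyl hydroperoxide CC(C)(C)OO
Why: Riley-type SeO2/t-BuOOH allylic hydroxylation (ene reaction, then 2,3-sigmatropic shift) should take the isopropenyl methyl first, because its ene step keeps the transient alkene outside the ring and this alkene, unlike C4=C15, is not deactivated by an allylic oxirane.

Step 15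
Reactants: 22 the diol
Product: 24 8α-(tert-butyldimethylsilyloxy)-1β,10α:2α,3α-diepoxygermacra-4(15),11(13)-dien-6α,12-olide, via lactol 23 (not isolated)
Conditions: MnO2 (excess), CH2Cl2, rt
Reagents that add atoms: none
Why: MnO2 oxidises only the allylic primary alcohol, the enal is trapped by the neighbouring 6α-hydroxyl as lactol 23, and this allylic lactol is oxidised on (oxidative lactonisation) to the trans-fused α-methylene lactone while O8 is still blocked.

Step 16
Reactants: 24 the silyl lactone
Product: 25 8α-hydroxy-1β,10α:2α,3α-diepoxygermacra-4(15),11(13)-dien-6α,12-olide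
Conditions: HF·pyridine, THF, 0 °C to rt
Reagents that add atoms: none
Why: Fluoride desilylation under weakly acidic conditions avoids both base-induced acyl shift of the lactone towards O8 and conjugate addition to the methylene lactone.

Step 17
Reactants: 25 the 8α-alcohol; 26 angelic acid
Product: 28 8α-angeloyloxy-1β,10α:2α,3α-diepoxygermacra-4(15),11(13)-dien-6α,12-olide, via mixed anhydride 27 (not isolated)
Conditions: 26, 2,4,6-trichlorobenzoyl chloride, Et3N, toluene, rt, filter; 25, toluene, 80 °C
Reagents that add atoms: none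
Why: Yamaguchi-type mixed-anhydride acylation without a nucleophilic catalyst, the variant that transfers the angeloyl group without Z-to-E isomerisation; C8 keeps its configuration because only the O–H bond reacts.

Step 18
Reactants: 28 the 5-deoxy angelate
Product: 29 target, 8α-angeloyloxy-1β,10α:2α,3α-diepoxy-5β-hydroxygermacra-4(15),11(13)-dien-6α,12-olide
Conditions: SeO2 (0.5 equiv), t-BuOOH (3 equiv), CH2Cl2, rt to 35 °C
Reagents that add atoms: tert-butyl hydroperoxide CC(C)(C)OO
Why: Riley-type allylic hydroxylation at the only reactive site (C5H2 next to C4=C15; C3–H is an oxirane C–H and the acrylate and angelate alkenes are electron-poor), in which the 2,3-shift should deliver oxygen to the outer face of the transient endocyclic C4=C5 bond, the face that also carries O6 when H6 eclipses the alkene, to give 5β-OH with C4=C15 restored.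

Compound list
1 | α-methylene-γ-butyrolactone | C=C1CCOC1=O | starting material
2 | 2-methylidenebutane-1,4-diol | C=C(CO)CCO | intermediate
3 | 3-(chloromethyl)but-3-en-1-ol | C=C(CCl)CCO | intermediate
4 | tert-butyl{[3-(chloromethyl)but-3-en-1-yl]oxy}dimethylsilane | C=C(CCl)CCO[Si](C)(C)C(C)(C)C | intermediate
5 | 3-methylbut-2-enal | CC(C)=CC=O | starting material
6 | allenylboronic acid pinacol ester | C=C=CB1OC(C)(C)C(C)(C)O1 | starting material
7 | (4S)-6-methylhept-5-en-1-yn-4-ol | C#CC[C@H](O)C=C(C)C | intermediate
8 | (4S)-4-(tert-butyldimethylsilyloxy)-6-methylhept-5-en-1-yne | C#CC[C@H](O[Si](C)(C)C(C)(C)C)C=C(C)C | intermediate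
9 | (E)-alkenyl(dimethyl)alane, Al on C1 cis to C14 | C[Al](C)/C=C(\C)C[C@H](O[Si](C)(C)C(C)(C)C)C=C(C)C | intermediate
10 | lithium butyl(dimethyl)alkenylalanate | [Li+].CCCC[Al-](C)(C)/C=C(\C)C[C@H](O[Si](C)(C)C(C)(C)C)C=C(C)C | intermediate
11 | (2E,5S)-5-(tert-butyldimethylsilyloxy)-3,7-dimethylocta-2,6-dien-1-ol | OC/C=C(\C)C[C@H](O[Si](C)(C)C(C)(C)C)C=C(C)C | intermediate
12 | (1R,10R,8S)-epoxy alcohol | OC[C@H]1O[C@]1(C)C[C@H](O[Si](C)(C)C(C)(C)C)C=C(C)C | intermediate
13 | epoxy aldehyde (C2 = CHO) | O=C[C@H]1O[C@]1(C)C[C@H](O[Si](C)(C)C(C)(C)C)C=C(C)C | intermediate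
14 | (γ-chloroallyl)diisopinocampheylborane, Cl cis to CH2B | Cl/C=C(\CB([C@@H]1C[C@@H]2C[C@H]([C@H]1C)C2(C)C)[C@@H]1C[C@@H]2C[C@H]([C@H]1C)C2(C)C)CCO[Si](C)(C)C(C)(C)C | intermediate
15 | (2R,3R)-syn-chlorohydrin | C=C(CCO[Si](C)(C)C(C)(C)C)[C@@H](Cl)[C@H](O)[C@H]1O[C@]1(C)C[C@H](O[Si](C)(C)C(C)(C)C)C=C(C)C | intermediate
16 | (1R,2S,3S,8S,10R)-bis-epoxide, prenyl terminus | C=C(CCO[Si](C)(C)C(C)(C)C)[C@@H]1O[C@@H]1[C@H]1O[C@]1(C)C[C@H](O[Si](C)(C)C(C)(C)C)C=C(C)C | intermediate
17 | 7-chloro-11(13)-ene (C7 epimers) | C=C(CCO[Si](C)(C)C(C)(C)C)[C@@H]1O[C@@H]1[C@H]1O[C@]1(C)C[C@H](O[Si](C)(C)C(C)(C)C)C(Cl)C(C)=C | intermediate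
18 | C6 primary alcohol | C=C(CCO)[C@@H]1O[C@@H]1[C@H]1O[C@]1(C)C[C@H](O[Si](C)(C)C(C)(C)C)C(Cl)C(C)=C | intermediate
19 | C6 aldehyde with C7 allylic chloride | C=C(CC=O)[C@@H]1O[C@@H]1[C@H]1O[C@]1(C)C[C@H](O[Si](C)(C)C(C)(C)C)C(Cl)C(C)=C | intermediate
20 | σ-allylchromium dichloride, Cr on C13 | C=C(CC=O)[C@@H]1O[C@@H]1[C@H]1O[C@]1(C)C[C@H](O[Si](C)(C)C(C)(C)C)/C=C(\C)C[Cr](Cl)Cl | intermediate
21 | ten-membered carbocycle, 6α-OH, 7β-isopropenyl, 8α-OTBS | O[C@@H]1CC(=C)[C@@H]2O[C@@H]2[C@H]2O[C@]2(C)C[C@H](O[Si](C)(C)C(C)(C)C)[C@H]1C(C)=C | intermediate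
22 | 6α,12-diol | O[C@@H]1CC(=C)[C@@H]2O[C@@H]2[C@H]2O[C@]2(C)C[C@H](O[Si](C)(C)C(C)(C)C)[C@H]1C(=C)CO | intermediate
23 | 6α,12-lactol (C12 epimers) | C=C1C(O)O[C@H]2[C@H]1[C@@H](O[Si](C)(C)C(C)(C)C)C[C@@]1(C)O[C@@H]1[C@H]1O[C@H]1C(=C)C2 | intermediate
24 | 8α-OTBS trans-lactone | C=C1C(=O)O[C@H]2[C@H]1[C@@H](O[Si](C)(C)C(C)(C)C)C[C@@]1(C)O[C@@H]1[C@H]1O[C@H]1C(=C)C2 | intermediate
25 | 8α-hydroxy lactone | C=C1C(=O)O[C@H]2[C@H]1[C@@H](O)C[C@@]1(C)O[C@@H]1[C@H]1O[C@H]1C(=C)C2 | intermediate
26 | angelic acid, (Z)-2-methylbut-2-enoic acid | C/C=C(/C)C(=O)O | starting material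
27 | angelic 2,4,6-trichlorobenzoic anhydride | C/C=C(/C)C(=O)OC(=O)c1c(Cl)cc(Cl)cc1Cl | intermediate
28 | 5-deoxy angelate | C=C1C(=O)O[C@H]2[C@H]1[C@@H](OC(=O)/C(C)=C\C)C[C@@]1(C)O[C@@H]1[C@H]1O[C@H]1C(=C)C2 | intermediate
29 | target | C=C1C(=O)O[C@H]2[C@H]1[C@@H](OC(=O)/C(C)=C\C)C[C@@]1(C)O[C@@H]1[C@H]1O[C@H]1C(=C)[C@@H]2O | target

Total step count: 18. Longest linear sequence: 15 steps (steps 4–18, from prenal).

Steps most likely to fail

1. Step 13.
What may go wrong:
- intermolecular coupling outrunning ring closure;
- halide- and chromium-assisted reductive opening of the vinyl oxirane;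
- drift of C4=C15 into conjugation with the aldehyde.

Fallback: leave one-electron chromium chemistry and the secondary chloride altogether. It sets out from 16. SeO2/t-BuOOH hydroxylates the E-methyl group of the more reactive trisubstituted prenyl alkene to the (E)-allylic alcohol F1. An Appel reaction (CBr4, PPh3) gives the primary (E)-allylic bromide F2. HF·pyridine frees the C6 primary alcohol F3, and Dess–Martin oxidation gives the bromo aldehyde F4. Indium powder in THF/H2O at high dilution then closes the same C6–C7 bond and comes back to the route at 21. This is a Barbier allylation by two-electron metal insertion in a neutral aqueous medium that leaves oxiranes alone.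

2. Step 9.
What may go wrong:
- metalation of the 2-substituted allylic chloride at the wrong site, or carbenoid decay;
- loss of the cis chloro-alkene geometry of 14;
- facial selectivity eroded by a mismatched epoxy aldehyde.

Fallback: make the oxirane on a preformed Z-alkene under hydroxyl direction. It sets out from 13. Still–Gennari olefination with bis(2,2,2-trifluoroethyl) [4-(tert-butyldimethylsilyloxy)-2-oxobutyl]phosphonate (KN(SiMe3)2, 18-crown-6, THF, −78 °C) gives the Z-enone F5. Corey–Bakshi–Shibata reduction ((S)-Me-CBS, BH3·SMe2) gives the (4R)-Z-allylic alcohol F6. VO(acac)2/t-BuOOH epoxidation, directed by the hydroxyl in the A1,3-controlled conformer, gives the cis-epoxy alcohol F7. Dess–Martin oxidation gives the epoxy ketone F8, and Wittig methylenation (Ph3P=CH2, THF, 0 °C) comes back to the route at 16.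

3. Step 18.
What may go wrong:
- a sluggish ene step at an alkene flanked by an oxirane and an acyloxy-bearing carbon;
- poor facial selectivity of oxygen delivery at C5.

Fallback: take C5 to the ketone level and set it by reduction. It sets out from 28. Allylic oxidation with CrO3·3,5-dimethylpyrazole (CH2Cl2, −20 °C) gives the cross-conjugated 5-ketone F9. Luche reduction (NaBH4, CeCl3·7H2O, MeOH, −78 °C) should deliver hydride from the ring periphery in the non-chelated conformer with C5=O opposed to the C6–O dipole. This gives the 5β-alcohol, syn to O6, and comes back to the route at 29.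

Further compounds
F1 | step 13 | (E)-13-hydroxy bis-epoxide | C=C(CCO[Si](C)(C)C(C)(C)C)[C@@H]1O[C@@H]1[C@H]1O[C@]1(C)C[C@H](O[Si](C)(C)C(C)(C)C)/C=C(\C)CO
F2 | step 13 | (E)-13-bromide | C=C(CCO[Si](C)(C)C(C)(C)C)[C@@H]1O[C@@H]1[C@H]1O[C@]1(C)C[C@H](O[Si](C)(C)C(C)(C)C)/C=C(\C)CBr
F3 | step 13 | (E)-13-bromide with free C6 alcohol | C=C(CCO)[C@@H]1O[C@@H]1[C@H]1O[C@]1(C)C[C@H](O[Si](C)(C)C(C)(C)C)/C=C(\C)CBr
F4 | step 13 | (E)-13-bromo C6 aldehyde | C=C(CC=O)[C@@H]1O[C@@H]1[C@H]1O[C@]1(C)C[C@H](O[Si](C)(C)C(C)(C)C)/C=C(\C)CBr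
F5 | step 9 | (2Z)-enone, C4 ketone | CC(C)(C)[Si](C)(C)OCCC(=O)/C=C\[C@H]1O[C@]1(C)C[C@H](O[Si](C)(C)C(C)(C)C)C=C(C)C
F6 | step 9 | (4R,2Z)-allylic alcohol | CC(C)(C)[Si](C)(C)OCC[C@@H](O)/C=C\[C@H]1O[C@]1(C)C[C@H](O[Si](C)(C)C(C)(C)C)C=C(C)C
F7 | step 9 | (4R)-hydroxy 1,10:2,3-bis-epoxide | CC(C)(C)[Si](C)(C)OCC[C@@H](O)[C@@H]1O[C@@H]1[C@H]1O[C@]1(C)C[C@H](O[Si](C)(C)C(C)(C)C)C=C(C)C
F8 | step 9 | 4-oxo 1,10:2,3-bis-epoxide | CC(C)(C)[Si](C)(C)OCCC(=O)[C@@H]1O[C@@H]1[C@H]1O[C@]1(C)C[C@H](O[Si](C)(C)C(C)(C)C)C=C(C)C
F9 | step 18 | 5-oxo angelate | C=C1C(=O)O[C@H]2[C@H]1[C@@H](OC(=O)/C(C)=C\C)C[C@@]1(C)O[C@@H]1[C@H]1O[C@H]1C(=C)C2=O
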